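The route rests on cutting the interflavan bond between C4 of ring C of the robinetinidol unit and C8 of the phloroglucinol ring of the catechin unit. The key step exploits two features: the C3 hydroxyl that sits cis to the C4 aryl group on ring C, and the 7-oxygen on ring A, para to the carbon that carries C4, which stabilises a C4 cation. A catechin-8-boronic acid is esterified onto the 3,4-diol of benzylated leucorobinetinidin; acid then ionises C4–O4 and boron, still held on O3, hands its aryl group to C4 from the O3 face. One operation forms the bond, fixes C8 (ipso) regiochemistry and sets C4. The precursor is a cyclic boronate joining both flavans through boron.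

Key step: step 7

Remark on the chemistry: (+)-dihydrorobinetin (2R,3R) and (+)-catechin (2R,3S) are assumed to be bought as single enantiomers, and they supply C2 and C3 of both units. Flavan numbering is used throughout. The β-face is the face of the C3 oxygen of the robinetinidol unit. The target is robinetinidol-(4β→8)-catechin (2,3-trans-3,4-cis in the upper unit, 4R).

Step 1
Reactants: 1 (+)-dihydrorobinetin
Product: 2 7,3',4',5'-tetra-O-benzyl-(2R,3R)-dihydrorobinetin
Conditions: BnBr (4.4 equiv), K2CO3, DMF, 0 °C → rt, N2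
Reagents that add atoms: benzyl bromide BrCc1ccccc1
Why: Williamson etherification of the four phenols, which are far more acidic than the secondary 3-OH, with a weak base at room temperature under nitrogen so that the C2 and C3 stereocenters of the 3-hydroxy ketone should stay untouched.

Step 2
Reactants: 2 7,3',4',5'-tetra-O-benzyl-(2R,3R)-dihydrorobinetin
Product: 3 7,3',4',5'-tetra-O-benzyl-(2R,3S,4R)-leucorobinetinidin (2,3-trans-3,4-trans flavan-3,4-diol)
Conditions: NaBH4, THF/MeOH, 0 °C; aq. NH4Cl
Reagents that add atoms: none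
Why: Borohydride 1,2-reduction of the aryl ketone, where axial hydride attack should give mainly the 3,4-trans diol; the C4 configuration is of no consequence because C4 is ionised in step 7.

Step 3
Reactants: 4 (+)-catechin
Product: 5 5,7,3',4'-tetra-O-benzyl-(+)-catechin
Conditions: BnBr (4.4 equiv), K2CO3, DMF, rt, N2
Reagents that add atoms: benzyl bromide BrCc1ccccc1
Why: Williamson etherification of the four phenols with a weak base that leaves the secondary 3-OH and both stereocenters untouched.

Step 4
Reactants: 5 5,7,3',4'-tetra-O-benzyl-(+)-catechin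
Product: 6 8-bromo-5,7,3',4'-tetra-O-benzyl-(+)-catechin
Conditions: NBS (1.0 equiv), CH2Cl2, −78 °C → rt
Reagents that add atoms: N-bromosuccinimide BrN1C(=O)CCC1=O
Why: Electrophilic aromatic bromination, which in 5,7-di-O-benzyl flavan-3-ols is expected to take place at C8 of the phloroglucinol ring in preference to C6.

Step 5
Reactants: 6 8-bromo-5,7,3',4'-tetra-O-benzyl-(+)-catechin
Product: 7 8-bromo-3,5,7,3',4'-penta-O-benzyl-(+)-catechin
Conditions: NaH, BnBr, DMF, 0 °C → rt
Reagents that add atoms: benzyl bromide BrCc1ccccc1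
Why: Williamson etherification of the secondary alkoxide, which removes the only free OH of this fragment that could compete for boron or for the cation in step 7.

Step 6
Reactants: 7 8-bromo-3,5,7,3',4'-penta-O-benzyl-(+)-catechin
Product: 10 3,5,7,3',4'-penta-O-benzyl-(+)-catechin-8-boronic acid, via 8-lithio arene 8 (not isolated), via lithium aryltrimethoxyborate 9 (not isolated)
Conditions: n-BuLi (1.1 equiv), THF, −78 °C; B(OMe)3, −78 → 0 °C; sat. aq. NH4Cl, 0 °C
Reagents that add atoms: trimethyl borate COB(OC)OC; water O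
Why: Bromine–lithium exchange gives an aryllithium stabilised by its two ortho oxygens, which is trapped by the trialkyl borate and hydrolysed under near-neutral conditions (standard boronic acid synthesis) to limit protodeboronation.

Step 7
Reactants: 3 7,3',4',5'-tetra-O-benzyl-(2R,3S,4R)-leucorobinetinidin; 10 3,5,7,3',4'-penta-O-benzyl-(+)-catechin-8-boronic acid
Product: 13 7,3',4',5'-tetra-O-benzyl-(2R,3S,4R)-robinetinidol-(4β→8)-3,5,7,3',4'-penta-O-benzyl-(2R,3S)-catechin, via cyclic 3,4-O-arylboronate 11 (not isolated), via 3-O-borate of the coupled flavan 12 (not isolated)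
Conditions: 10 (1.2 equiv), 4 Å MS, CH2Cl2, rt, 2 h; then TMSOTf (0.2 equiv), 5 mM, −78 → −30 °C; aq. NaHCO3
Reagents that add atoms: none
Why: Proposed new method: boronic acid 10 condenses with the trans-diol of 3 to the cyclic boronate 11, TMSOTf ionises the benzylic C4–O bond (the cation is an oxocarbenium-like para-quinone methide stabilised by the 7-benzyloxy group), and the aryl group on boron, still held on O3, attacks C4 through its ipso carbon C8 in a five-membered cyclic transition state (C4–C3–O3–B–C8), after which the O3–B bond of 12 is hydrolysed on work-up. The closest known reaction types are the Petasis borono-Mannich reaction (aryl transfer from a hydroxyl-bound boronate to an adjacent cationic carbon), the cis-selective addition of boronates to 3-hydroxy N-acyliminium ions, and the TMSOTf-catalysed Friedel–Crafts coupling of flavan-4-yl cations with flavan-3-ol nucleophiles. The only ring closed is the temporary 1,3,2-dioxaborolane of 11 (reversible double condensation, five-membered, trans-fused on ring C), which is opened again in the same flask; no ring of the product is formed here. The new stereocenter C4 is controlled by the C3 oxygen: boron sits on the β-face with O3, reachable through the ring C conformer with O3 pseudo-axial, so the aryl group should be delivered cis to O3 and trans to the C2 aryl group, giving 4R. The step needs C8 over C6 selectivity, secured because the carbon that carried boron is the one that bonds, and β- over α-face and intra- over intermolecular attack, secured by the tether, high dilution and low temperature. Full benzylation leaves no competing OH nucleophile, and the 5-deoxy ring A should keep the new bond stable to the acid.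

Step 8
Reactants: 13 7,3',4',5'-tetra-O-benzyl-(2R,3S,4R)-robinetinidol-(4β→8)-3,5,7,3',4'-penta-O-benzyl-(2R,3S)-catechin
Product: 14 robinetinidol-(4β→8)-catechin (CNP0261864.3)
Conditions: H2 (1 atm), Pd(OH)2 on carbon, THF/MeOH/H2O, rt; filtration under N2, lyophilisation
Reagents that add atoms: none
Why: Hydrogenolysis of the nine benzyl ethers over Pd(OH)2 on carbon, a global deprotection that should leave the interflavan C4–C8 bond and all five stereocenters of the benzylated dimer intact.

Compound list
1 | (+)-dihydrorobinetin, (2R,3R)-3,7-dihydroxy-2-(3,4,5-trihydroxyphenyl)chroman-4-one | Oc1ccc2c(c1)O[C@H](c1cc(O)c(O)c(O)c1)[C@@H](O)C2=O | starting material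
2 | (2R,3R)-7-benzyloxy-3-hydroxy-2-[3,4,5-tris(benzyloxy)phenyl]chroman-4-one | c1ccccc1COc1ccc2c(c1)O[C@H](c1cc(OCc3ccccc3)c(OCc3ccccc3)c(OCc3ccccc3)c1)[C@@H](O)C2=O | intermediate
3 | (2R,3S,4R)-7-benzyloxy-2-[3,4,5-tris(benzyloxy)phenyl]chromane-3,4-diol (2,3-trans-3,4-trans) | c1ccccc1COc1ccc2c(c1)O[C@H](c1cc(OCc3ccccc3)c(OCc3ccccc3)c(OCc3ccccc3)c1)[C@@H](O)[C@@H]2O | intermediate
4 | (+)-catechin, (2R,3S)-2-(3,4-dihydroxyphenyl)chromane-3,5,7-triol | c1c(O)cc(O)c2c1O[C@H](c1ccc(O)c(O)c1)[C@@H](O)C2 | starting material
5 | (2R,3S)-5,7-bis(benzyloxy)-2-[3,4-bis(benzyloxy)phenyl]chroman-3-ol | c1c(OCc3ccccc3)cc(OCc3ccccc3)c2c1O[C@H](c1ccc(OCc3ccccc3)c(OCc3ccccc3)c1)[C@@H](O)C2 | intermediate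
6 | (2R,3S)-5,7-bis(benzyloxy)-2-[3,4-bis(benzyloxy)phenyl]-8-bromochroman-3-ol | Brc1c(OCc3ccccc3)cc(OCc3ccccc3)c2c1O[C@H](c1ccc(OCc3ccccc3)c(OCc3ccccc3)c1)[C@@H](O)C2 | intermediate
7 | (2R,3S)-3,5,7-tris(benzyloxy)-2-[3,4-bis(benzyloxy)phenyl]-8-bromochromane | Brc1c(OCc3ccccc3)cc(OCc3ccccc3)c2c1O[C@H](c1ccc(OCc3ccccc3)c(OCc3ccccc3)c1)[C@@H](OCc1ccccc1)C2 | intermediate
8 | 8-lithio derivative of 7 (aryllithium at C8, not isolated) | [Li]c1c(OCc3ccccc3)cc(OCc3ccccc3)c2c1O[C@H](c1ccc(OCc3ccccc3)c(OCc3ccccc3)c1)[C@@H](OCc1ccccc1)C2 | intermediate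
9 | lithium trimethoxy(penta-O-benzylcatechin-8-yl)borate (not isolated) | [Li+].CO[B-](OC)(OC)c1c(OCc3ccccc3)cc(OCc3ccccc3)c2c1O[C@H](c1ccc(OCc3ccccc3)c(OCc3ccccc3)c1)[C@@H](OCc1ccccc1)C2 | intermediate
10 | [(2R,3S)-3,5,7-tris(benzyloxy)-2-[3,4-bis(benzyloxy)phenyl]chroman-8-yl]boronic acid | OB(O)c1c(OCc3ccccc3)cc(OCc3ccccc3)c2c1O[C@H](c1ccc(OCc3ccccc3)c(OCc3ccccc3)c1)[C@@H](OCc1ccccc1)C2 | intermediate
11 | cyclic boronate: O3 and O4 of diol 3 bridged by the boron of 10 (trans-fused 1,3,2-dioxaborolane bearing the catechin C8 aryl group on boron, not isolated) | c1ccccc1COc1ccc2c(c1)O[C@H](c1cc(OCc3ccccc3)c(OCc3ccccc3)c(OCc3ccccc3)c1)[C@@H](O5)[C@@H]2OB5c1c(OCc3ccccc3)cc(OCc3ccccc3)c2c1O[C@H](c1ccc(OCc3ccccc3)c(OCc3ccccc3)c1)[C@@H](OCc1ccccc1)C2 | intermediate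
12 | 3-O-borate ester of 13 after aryl transfer (drawn as the dihydroxyboryl ether formed on quench, not isolated) | c1ccccc1COc1ccc2c(c1)O[C@H](c1cc(OCc3ccccc3)c(OCc3ccccc3)c(OCc3ccccc3)c1)[C@@H](OB(O)O)[C@H]2c1c(OCc3ccccc3)cc(OCc3ccccc3)c2c1O[C@H](c1ccc(OCc3ccccc3)c(OCc3ccccc3)c1)[C@@H](OCc1ccccc1)C2 | intermediate
13 | nona-O-benzyl robinetinidol-(4β→8)-catechin with free upper 3-OH: upper unit (2R,3S,4R), 7,3',4',5'-tetra-O-benzyl; lower unit (2R,3S), 3,5,7,3',4'-penta-O-benzyl | c1ccccc1COc1ccc2c(c1)O[C@H](c1cc(OCc3ccccc3)c(OCc3ccccc3)c(OCc3ccccc3)c1)[C@@H](O)[C@H]2c1c(OCc3ccccc3)cc(OCc3ccccc3)c2c1O[C@H](c1ccc(OCc3ccccc3)c(OCc3ccccc3)c1)[C@@H](OCc1ccccc1)C2 | intermediate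
14 | robinetinidol-(4β→8)-catechin, upper unit (2R,3S,4R), lower unit (2R,3S) | Oc1ccc2c(c1)O[C@H](c1cc(O)c(O)c(O)c1)[C@@H](O)[C@H]2c1c(O)cc(O)c2c1O[C@H](c1ccc(O)c(O)c1)[C@@H](O)C2 | target

Total step count: 8. Longest linear sequence: 6 (steps 3, 4, 5, 6, 7, 8).

Steps most likely to fail

Step 7 (proposed new method). The aryl transfer from boron may be outrun by protodeboronation of the electron-rich boronate under the acid, or by untethered intermolecular attack of a second arene on the α-face or through C6, which would erode facial and site selectivity.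

Step 6. The aryllithium may be protonated before it is trapped, and the 2,6-dioxygenated boronic acid may lose boron by ipso-protonation during aqueous work-up and chromatography. The fallback sets out from bromide 7 and avoids both the organolithium and the handling of the free acid. Miyaura borylation (B2pin2, KOAc, Pd2(dba)3, XPhos, dioxane, 100 °C) gives the chromatography-stable pinacol boronate F1. KHF2 in aqueous MeOH converts it to the crystalline potassium trifluoroborate F2, which serves as the storage form. Stirring F2 with silica gel and water in EtOAc immediately before use unmasks the boronic acid, which is used crude, and the route is rejoined at 10.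

Step 1. Under base the 3-hydroxy ketone may enolise, which opens the way to C2/C3 epimerisation through ring opening and to air oxidation to the flavonol. The fallback sets out from 1 and removes the ketone before any base is used. NaBH4 in EtOH at 0 °C reduces 1 to free (+)-leucorobinetinidin F3. Its four phenols are then benzylated (BnBr, K2CO3, DMF, rt, N2), and the route is rejoined at 3.

Further compounds
F1 | step 6 | pinacol ester of boronic acid 10 | CC1(C)OB(OC1(C)C)c1c(OCc3ccccc3)cc(OCc3ccccc3)c2c1O[C@H](c1ccc(OCc3ccccc3)c(OCc3ccccc3)c1)[C@@H](OCc1ccccc1)C2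
F2 | step 6 | potassium (penta-O-benzylcatechin-8-yl)trifluoroborate | [K+].F[B-](F)(F)c1c(OCc3ccccc3)cc(OCc3ccccc3)c2c1O[C@H](c1ccc(OCc3ccccc3)c(OCc3ccccc3)c1)[C@@H](OCc1ccccc1)C2
F3 | step 1 | (+)-leucorobinetinidin, (2R,3S,4R)-2-(3,4,5-trihydroxyphenyl)chromane-3,4,7-triol | Oc1ccc2c(c1)O[C@H](c1cc(O)c(O)c(O)c1)[C@@H](O)[C@@H]2O
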